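**Retrosynthetic overview**

1. The spermine chain is numbered N1 (primary amine), C2–C4, N5 (tertiary amide), C6–C9, N10 (secondary amine), C11–C13, N14 (secondary amide). The plan rests on the four-carbon link C6–C9 between N5 and N10, read as an N5-allyl group (C6–C8) plus one carbon (C9) taken from carbon monoxide.
2. Kukoamine B 18 ⇐ N1-Boc compound 17 (acid) ⇐ fully protected 16 (hydrogenolysis of one N-benzyl and four O-benzyl groups).
3. 16 ⇐ fragment 1 (9, N5-allyl tertiary amide) + fragment 2 (12, N10-benzyl secondary amine already carrying the N14 amide) + CO/H2; rhodium-catalysed hydroaminomethylation forms C8–C9 and C9–N10.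
4. 9 ⇐ acid 4 + N-allyl amine 7 (from bromide 5 and allylamine 6); 12 ⇐ acid 4 + N-benzylpropane-1,3-diamine 10; 4 ⇐ dihydrocaffeic acid 1.
5. No ring is formed at any stage (both catechol rings arrive intact in 1) and the target has no stereocentre.

Key step: step 6

Assumption: the target is taken as the free base drawn. It should be isolated and stored as its dihydrochloride, and neutralised under argon only when the free base is needed, because the catechols oxidise in air at basic pH.

**Route**

Step 1
Reactants: 1 3-(3,4-dihydroxyphenyl)propanoic acid; 2 benzyl bromide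
Product: 3 benzyl 3-[3,4-bis(benzyloxy)phenyl]propanoate
Conditions: BnBr (3.5 equiv), K2CO3 (4 equiv), degassed DMF, 60 °C
Reagents that add atoms: benzyl bromide (2), BrCc1ccccc1
Why: Williamson etherification of both phenols together with O-alkylation of the carboxylate, all SN2 displacements on a benzylic bromide; exclusion of air keeps the catecholate from oxidising.

Step 2
Reactants: 3 benzyl 3-[3,4-bis(benzyloxy)phenyl]propanoate
Product: 4 3-[3,4-bis(benzyloxy)phenyl]propanoic acid
Conditions: LiOH·H2O (3 equiv), THF/H2O (3:1), 40 °C; then 1 M HCl to pH 2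
Reagents that add atoms: lithium hydroxide, [Li+].[OH-]
Why: Saponification of the benzyl ester by acyl–oxygen cleavage; the aryl benzyl ethers are inert to hydroxide.

Step 3
Reactants: 5 tert-butyl (3-bromopropyl)carbamate; 6 allylamine
Product: 7 tert-butyl [3-(prop-2-enylamino)propyl]carbamate
Conditions: allylamine (8 equiv), K2CO3 (1.5 equiv), MeCN, rt; excess allylamine evaporated
Reagents that add atoms: allylamine (6), C=CCN
Why: SN2 N-alkylation in which the large excess of the volatile primary amine should suppress a second alkylation; this polarity is chosen over allyl bromide with the Boc-diamine for that reason, and the carbamate N–H is too weakly nucleophilic to cyclise with K2CO3 at room temperature.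

Step 4
Reactants: 4 3-[3,4-bis(benzyloxy)phenyl]propanoic acid; 7 tert-butyl [3-(prop-2-enylamino)propyl]carbamate
Product: 9 N-(prop-2-enyl)-N-{3-[(tert-butoxycarbonyl)amino]propyl}-3-[3,4-bis(benzyloxy)phenyl]propanamide (fragment 1), via benzotriazol-1-yl ester 8 (not isolated)
Conditions: DCC (1.1 equiv), HOBt (1.1 equiv), CH2Cl2, 0 °C to rt
Reagents that add atoms: none
Why: Carbodiimide amide coupling through the HOBt active ester; the unhindered dialkylamine is the only nucleophilic nitrogen, since the carbamate N–H is not acylated under these conditions.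

Step 5
Reactants: 4 3-[3,4-bis(benzyloxy)phenyl]propanoic acid; 10 N-benzylpropane-1,3-diamine
Product: 12 N-[3-(benzylamino)propyl]-3-[3,4-bis(benzyloxy)phenyl]propanamide (fragment 2), via acyl imidazolide 11 (not isolated)
Conditions: 1,1'-carbonyldiimidazole (1.0 equiv), THF, rt, 1 h; then added dropwise to 10 (1.2 equiv), THF, −10 °C to rt
Reagents that add atoms: none
Why: Amide formation through an N-acylimidazole, a mild acylating agent that reacts much faster with an unhindered primary amine than with a secondary amine; the benzyl group adds steric shielding at the secondary nitrogen, and inverse addition at low temperature keeps the diamine in excess.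

Step 6
Reactants: 9 fragment 1; 12 fragment 2; 13 carbon monoxide
Product: 16 N1-Boc-N10-benzyl-N5,N14-bis{3-[3,4-bis(benzyloxy)phenyl]propanoyl}spermine, via linear aldehyde 14 (not isolated), via enamine 15 (not isolated)
Conditions: 9 (1.0 equiv), 12 (1.05 equiv), [Rh(cod)2]BF4 (1 mol %), Xantphos (4 mol %), CO (7 bar), H2 (33 bar), toluene/MeOH (1:1), 110 °C
Reagents that add atoms: carbon monoxide (13), [C-]#[O+]
Why: Hydroaminomethylation, a tandem hydroformylation and reductive amination: the rhodium hydride formed from [Rh(cod)2]BF4, Xantphos and CO/H2 adds across the allyl C7=C8 bond with the metal on terminal C8, CO insertion and hydrogenolysis of the acyl give the linear 4-amidobutanal 14, the secondary amine of 12 condenses with it to the iminium ion or enamine 15, and the same hydride reduces this to the tertiary amine, so C8–C9 and C9–N10 form in one flask. The closest known reaction type is the rhodium/Xantphos hydroaminomethylation of terminal alkenes with secondary amines, together with the linear-selective hydroformylation of N-allyl amides and imides. No ring is closed and no stereocentre is created. The step needs linear over branched regioselectivity and suppression of allyl-to-enamide isomerisation; the wide bite angle of Xantphos should secure both by holding the two phosphines bis-equatorial and disfavouring the amide-chelated branched alkyl. It also needs a single alkylation at N10, which the benzyl cap ensures, and an aldehyde that is not trapped, which holds because N5 is fully substituted and the carbamate N1–H could reach C9 only through a nine-membered ring. Benzyl ethers, the N-benzyl group, the Boc group and both amides should be inert to the homogeneous rhodium phosphine carbonyl hydride.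

Step 7
Reactants: 16 N1-Boc-N10-benzyl-N5,N14-bis{3-[3,4-bis(benzyloxy)phenyl]propanoyl}spermine
Product: 17 N1-Boc-N5,N14-bis[3-(3,4-dihydroxyphenyl)propanoyl]spermine (N1-Boc-kukoamine B)
Conditions: H2 (3 bar), Pd(OH)2/C (20 wt %), THF/EtOH (1:1), AcOH (3 equiv), rt; filtered and concentrated under argon, used directly
Reagents that add atoms: none
Why: Heterogeneous hydrogenolysis of the four benzylic C–O bonds and the benzylic C–N bond; acetic acid protonates the amines, which should speed N-debenzylation, limit catalyst poisoning and suppress N-alkylation by the alcohol solvent, while the carbamate, the amides and the arene rings are untouched.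

Step 8
Reactants: 17 N1-Boc-kukoamine B
Product: 18 kukoamine B
Conditions: HCl (4 M in 1,4-dioxane), MeOH, 0 °C to rt; dihydrochloride collected, free base released on a weakly basic ion-exchange resin under argon
Reagents that add atoms: none
Why: Acidolysis of the tert-butyl carbamate, with loss of the tert-butyl cation as 2-methylpropene and decarboxylation of the carbamic acid; both amides are stable, and the catechols are protected from air oxidation in acid.

**Compound list**

1 | 3-(3,4-dihydroxyphenyl)propanoic acid (dihydrocaffeic acid) | OC(=O)CCc1ccc(O)c(O)c1 | starting material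
2 | benzyl bromide | BrCc1ccccc1 | starting material
3 | benzyl 3-[3,4-bis(benzyloxy)phenyl]propanoate | O=C(CCc1ccc(OCc2ccccc2)c(OCc2ccccc2)c1)OCc1ccccc1 | intermediate
4 | 3-[3,4-bis(benzyloxy)phenyl]propanoic acid | OC(=O)CCc1ccc(OCc2ccccc2)c(OCc2ccccc2)c1 | intermediate
5 | tert-butyl (3-bromopropyl)carbamate | CC(C)(C)OC(=O)NCCCBr | starting material
6 | allylamine (prop-2-en-1-amine) | C=CCN | starting material
7 | tert-butyl [3-(prop-2-enylamino)propyl]carbamate | C=CCNCCCNC(=O)OC(C)(C)C | intermediate
8 | benzotriazol-1-yl 3-[3,4-bis(benzyloxy)phenyl]propanoate (HOBt active ester) | O=C(CCc1ccc(OCc2ccccc2)c(OCc2ccccc2)c1)On1nnc2ccccc12 | intermediate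
9 | N-(prop-2-enyl)-N-{3-[(tert-butoxycarbonyl)amino]propyl}-3-[3,4-bis(benzyloxy)phenyl]propanamide (fragment 1) | C=CCN(CCCNC(=O)OC(C)(C)C)C(=O)CCc1ccc(OCc2ccccc2)c(OCc2ccccc2)c1 | intermediate
10 | N-benzylpropane-1,3-diamine | NCCCNCc1ccccc1 | starting material
11 | 1-{3-[3,4-bis(benzyloxy)phenyl]propanoyl}imidazole (acyl imidazolide) | O=C(CCc1ccc(OCc2ccccc2)c(OCc2ccccc2)c1)n1ccnc1 | intermediate
12 | N-[3-(benzylamino)propyl]-3-[3,4-bis(benzyloxy)phenyl]propanamide (fragment 2) | O=C(CCc1ccc(OCc2ccccc2)c(OCc2ccccc2)c1)NCCCNCc1ccccc1 | intermediate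
13 | carbon monoxide | [C-]#[O+] | starting material
14 | N-{3-[(tert-butoxycarbonyl)amino]propyl}-N-(4-oxobutyl)-3-[3,4-bis(benzyloxy)phenyl]propanamide (linear aldehyde) | O=CCCCN(CCCNC(=O)OC(C)(C)C)C(=O)CCc1ccc(OCc2ccccc2)c(OCc2ccccc2)c1 | intermediate
15 | (E)-enamine from 14 and 12: compound 16 with a C8=C9 double bond | CC(C)(C)OC(=O)NCCCN(CC/C=C/N(Cc1ccccc1)CCCNC(=O)CCc1ccc(OCc2ccccc2)c(OCc2ccccc2)c1)C(=O)CCc1ccc(OCc2ccccc2)c(OCc2ccccc2)c1 | intermediate
16 | N1-Boc-N10-benzyl-N5,N14-bis{3-[3,4-bis(benzyloxy)phenyl]propanoyl}spermine | CC(C)(C)OC(=O)NCCCN(CCCCN(Cc1ccccc1)CCCNC(=O)CCc1ccc(OCc2ccccc2)c(OCc2ccccc2)c1)C(=O)CCc1ccc(OCc2ccccc2)c(OCc2ccccc2)c1 | intermediate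
17 | N1-Boc-N5,N14-bis[3-(3,4-dihydroxyphenyl)propanoyl]spermine (N1-Boc-kukoamine B) | CC(C)(C)OC(=O)NCCCN(CCCCNCCCNC(=O)CCc1ccc(O)c(O)c1)C(=O)CCc1ccc(O)c(O)c1 | intermediate
18 | kukoamine B | NCCCN(CCCCNCCCNC(=O)CCc1ccc(O)c(O)c1)C(=O)CCc1ccc(O)c(O)c1 | target

**Step count**

Total: 8 steps. Longest linear sequence: 6 steps (1 → 3 → 4 → 9 or 12 → 16 → 17 → 18).

**Steps most likely to fail**

1. Step 6 (hydroaminomethylation). The rhodium hydride may isomerise the N-allyl group to the N-prop-1-enyl enamide, amide-oxygen chelation may steer hydroformylation to the branched aldehyde, or the alkene may simply be hydrogenated. The aldehyde may also self-condense under amine catalysis, and reversible capture of the iminium ion by N14–H as a six-membered aminal may slow the final reduction. Fallback, setting out from 5 and returning at 16, with C9 supplied by an acetal carbon instead of CO: 5 is alkylated with an excess of 4,4-diethoxybutan-1-amine (K2CO3, MeCN, rt) to give tert-butyl {3-[(4,4-diethoxybutyl)amino]propyl}carbamate F1. Coupling of F1 with acid 4 (DCC, HOBt, CH2Cl2, through active ester 8) should give N-{3-[(tert-butoxycarbonyl)amino]propyl}-N-(4,4-diethoxybutyl)-3-[3,4-bis(benzyloxy)phenyl]propanamide F2. Mild acetal hydrolysis (catalytic p-TsOH, acetone/H2O, rt) releases aldehyde 14 with the Boc group intact. Reductive amination of 14 with amine 12 (NaBH(OAc)3, AcOH, 1,2-dichloroethane, rt) then reaches 16.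

2. Step 5 (primary-selective acylation). Competing acylation at the secondary benzylamine nitrogen, or double acylation, would erode the yield of fragment 2 and give isomers that are hard to separate. Fallback, setting out from 4 and returning at 12: imidazolide 11, made from 4 as before, is added to a large excess of propane-1,3-diamine (THF, 0 °C) to give N-(3-aminopropyl)-3-[3,4-bis(benzyloxy)phenyl]propanamide F3. Condensation of F3 with benzaldehyde in MeOH forms N-[3-(benzylideneamino)propyl]-3-[3,4-bis(benzyloxy)phenyl]propanamide F4, which is reduced in the same flask with NaBH4 to 12; the benzyl group is thus placed on nitrogen only after the amide is secure.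

3. Step 7 (global hydrogenolysis). Cleavage of the tertiary N-benzyl group may stall through catalyst poisoning by the free amines, the liberated secondary amine may be N-alkylated by the alcohol solvent, and the unmasked catechols may oxidise during filtration. Fallback, setting out from 16 and returning at 18, with the order of deprotection inverted: HCl (4 M in 1,4-dioxane, CH2Cl2, 0 °C to rt) removes the Boc group first to give N10-benzyl-N5,N14-bis{3-[3,4-bis(benzyloxy)phenyl]propanoyl}spermine F5 as its dihydrochloride. Hydrogenolysis of this fully protonated salt (H2, Pd/C, MeOH/H2O, rt) should then deliver 18 directly as the dihydrochloride, bypassing 17 and leaving toluene as the only by-product of the last step.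

**Further compounds**

F1 | step 6 | tert-butyl {3-[(4,4-diethoxybutyl)amino]propyl}carbamate | CCOC(OCC)CCCNCCCNC(=O)OC(C)(C)C
F2 | step 6 | N-{3-[(tert-butoxycarbonyl)amino]propyl}-N-(4,4-diethoxybutyl)-3-[3,4-bis(benzyloxy)phenyl]propanamide | CCOC(OCC)CCCN(CCCNC(=O)OC(C)(C)C)C(=O)CCc1ccc(OCc2ccccc2)c(OCc2ccccc2)c1
F3 | step 5 | N-(3-aminopropyl)-3-[3,4-bis(benzyloxy)phenyl]propanamide | NCCCNC(=O)CCc1ccc(OCc2ccccc2)c(OCc2ccccc2)c1
F4 | step 5 | N-[3-(benzylideneamino)propyl]-3-[3,4-bis(benzyloxy)phenyl]propanamide | O=C(CCc1ccc(OCc2ccccc2)c(OCc2ccccc2)c1)NCCC/N=C/c1ccccc1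
F5 | step 7 | N10-benzyl-N5,N14-bis{3-[3,4-bis(benzyloxy)phenyl]propanoyl}spermine | NCCCN(CCCCN(Cc1ccccc1)CCCNC(=O)CCc1ccc(OCc2ccccc2)c(OCc2ccccc2)c1)C(=O)CCc1ccc(OCc2ccccc2)c(OCc2ccccc2)c1
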